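The route rests on disconnecting the C5–C6 bond of the 3,6-dihydro-2H-pyran ring, between the allylic OCH2 carbon and the vinylic carbon that carries the homofarnesyl chain. The pyran is traced back to its silicon analogue, a 1,2-oxasiline in which SiMe2 occupies the place of C6; a ruthenium-catalysed endo-dig trans-hydrosilylation of a homopropargylic alcohol builds it and fixes position and geometry of the C4=C5 bond. In the key step formaldehyde and Me3SiOTf convert the Si–O1 bond into an O1=C6 oxocarbenium ion, and ipso attack of C5 closes the ring with loss of silicon. The step exploits the O1–C6H2–C5=C4 allylic ether unit of the pyran ring.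

Key step: step 5

Assumption: ethyl (S)-3,4-epoxybutanoate (5) is taken as a catalogue compound (otherwise one step, Ag2O, from commercial ethyl (S)-4-chloro-3-hydroxybutanoate), and farnesyl bromide as the commercial (2E,6E) isomer.

Step 1
Reactants: 1 1-(trimethylsilyl)propyne; 2 (2E,6E)-farnesyl bromide
Product: 4 (5E,9E)-6,10,14-trimethylpentadeca-5,9,13-trien-1-yne, via silylated enyne 3 (not isolated)
Conditions: n-BuLi, THF, −78 → −20 °C; 2, −78 → 0 °C; then MeOH, K2CO3 (cat.), rt
Reagents that add atoms: none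
Why: Propargylic lithiation of 1 gives a silyl-capped propargyl anion that alkylates the primary allylic bromide by direct SN2 (the silyl group suppresses allenyl products), and carbonate/methanol C-desilylation frees the terminal alkyne without touching the E alkenes (propargyl anion alkylation).

Step 2
Reactants: 4 (5E,9E)-6,10,14-trimethylpentadeca-5,9,13-trien-1-yne; 5 ethyl (S)-3,4-epoxybutanoate
Product: 6 ethyl (3R,9E,13E)-3-hydroxy-10,14,18-trimethylnonadeca-9,13,17-trien-5-ynoate
Conditions: n-BuLi, THF, −78 °C; BF3·OEt2; then 5 (1.3 equiv), −78 °C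
Reagents that add atoms: none
Why: Yamaguchi–Hirao alkynylation: the non-basic alkynyl trifluoroborate opens the BF3-activated epoxide at its terminal CH2 faster than it attacks the ester, and the C–O bond of the stereocenter is not touched, so (S)-5 gives (3R)-6 (the descriptor changes only through the priority rules).

Step 3
Reactants: 6 ethyl (3R,9E,13E)-3-hydroxy-10,14,18-trimethylnonadeca-9,13,17-trien-5-ynoate
Product: 9 ethyl (3R,9E,13E)-3-hydroxy-10,14,18-trimethyl-2-methylidenenonadeca-9,13,17-trien-5-ynoate, via Mannich base 7 (not isolated), via ammonium iodide 8 (not isolated)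
Conditions: LiN(iPr)2 (2.2 equiv), THF, −78 → −20 °C; CH2=NMe2+ I−, −78 → 0 °C; aq. work-up; crude + MeI, CH2Cl2, rt; evaporate; DBU, CH2Cl2, rt
Reagents that add atoms: Eschenmoser's salt (N,N-dimethylmethyleneiminium iodide), C=[N+](C)C.[I-]
Why: Fráter–Seebach dianion Mannich reaction followed by Hofmann-type elimination: the alkoxide–enolate dianion is C-aminomethylated, and N-methylation then DBU-induced loss of trimethylamine gives the α-methylene ester; the dianion cannot expel oxide, the carbinol center is untouched and the transient α-center is destroyed.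

Step 4
Reactants: 9 ethyl (3R,9E,13E)-3-hydroxy-10,14,18-trimethyl-2-methylidenenonadeca-9,13,17-trien-5-ynoate
Product: 11 ethyl 2-[(6R)-2,2-dimethyl-3-[(3E,7E)-4,8,12-trimethyltrideca-3,7,11-trien-1-yl]-5,6-dihydro-2H-1,2-oxasilin-6-yl]prop-2-enoate, via dimethylsilyl ether 10 (not isolated)
Conditions: (HMe2Si)2NH, neat, rt → 50 °C; evaporate; [Cp*Ru(MeCN)3]PF6 (3 mol %), CH2Cl2, 0 °C → rt
Reagents that add atoms: 1,1,3,3-tetramethyldisilazane, C[SiH](C)N[SiH](C)C
Why: Trost intramolecular alkyne hydrosilylation: the cationic Cp*Ru catalyst adds Si–H trans across the alkyne, and a trans addition from an oxygen-tethered silane is only possible in the 6-endo-dig mode, which places silicon on the chain-bearing alkyne carbon cis to the ring CH2; alkenes and the acrylate are not substrates of this catalyst.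

Step 5
Reactants: 11 ethyl 2-[(6R)-2,2-dimethyl-3-[(3E,7E)-4,8,12-trimethyltrideca-3,7,11-trien-1-yl]-5,6-dihydro-2H-1,2-oxasilin-6-yl]prop-2-enoate
Product: 13 ethyl 2-[(2R)-5-[(3E,7E)-4,8,12-trimethyltrideca-3,7,11-trien-1-yl]-3,6-dihydro-2H-pyran-2-yl]prop-2-enoate, via oxocarbenium triflate 12 (not isolated)
Conditions: (CH2O)n (1.3 equiv), Me3SiOTf (1.3 equiv), 2,6-di-tert-butyl-4-methylpyridine (0.3 equiv), CH2Cl2, −78 → −30 °C; aq. NaHCO3
Reagents that add atoms: paraformaldehyde (as formaldehyde), C=O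
Why: Proposed new method: Me3SiOTf-activated formaldehyde is captured by the ring oxygen of 11, silicon migrates from O1 to the hemiacetal oxygen and loss of that siloxy group gives oxocarbenium ion 12 (O1=C6H2), in which C5, the silicon-bearing carbon of the Z-vinylsilane, attacks C6; the C4 cation is β-silicon-stabilized and collapses to the C4=C5 alkene by loss of the silyl group as Me3SiOSiMe2OTf. The closest known reaction types are the silyl-Prins (vinylsilane-terminated oxocarbenium) cyclization of (Z)-4-silylbut-3-en-1-ols with aldehydes to 3,6-dihydro-2H-pyrans and the Me3SiOTf-mediated formation of oxocarbenium ions from silyl ethers and aldehydes; what is new is that one silicon serves as oxygen substituent and as electrofuge, so that SiMe2 is exchanged for CH2 within the ring. The pyran ring closes in a 6-endo-trig mode with respect to the C4=C5 bond (the C6=O1 bond is endocyclic too). No stereocenter is formed, and C2 is preserved because a 2-oxonia-Cope shift would need an acrylate-conjugated, destabilized oxocarbenium ion. The step needs ipso regioselectivity (C5 instead of C4) and chemoselectivity over the three trisubstituted chain alkenes: the β-silicon effect, the six-membered transition state and the Z geometry inherited from the oxasiline (silicon cis to C3) secure the first, while the low temperature, the near-stoichiometric formaldehyde and the hindered pyridine (which removes triflic acid) secure the second.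

Step 6
Reactants: 13 ethyl 2-[(2R)-5-[(3E,7E)-4,8,12-trimethyltrideca-3,7,11-trien-1-yl]-3,6-dihydro-2H-pyran-2-yl]prop-2-enoate
Product: 14 2-[(2R)-5-[(3E,7E)-4,8,12-trimethyltrideca-3,7,11-trien-1-yl]-3,6-dihydro-2H-pyran-2-yl]prop-2-enoic acid (CNP0171598.2)
Conditions: LiOH·H2O (3 equiv), THF/H2O 3:1, 0 °C → rt; then cold 0.5 M HCl to pH 3
Reagents that add atoms: lithium hydroxide, [Li+].[OH-]
Why: Ester saponification (BAc2): the α-branched acrylate adds hydroxide only reversibly, the ring ether oxygen is too poor a leaving group for SN2′ loss, and C2 carries no acidic hydrogen, so the configuration should be kept.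

Compound list
1 | 1-(trimethylsilyl)propyne | CC#C[Si](C)(C)C | starting material
2 | (2E,6E)-farnesyl bromide | BrC/C=C(\C)CC/C=C(\C)CCC=C(C)C | starting material
3 | trimethyl[(5E,9E)-6,10,14-trimethylpentadeca-5,9,13-trien-1-yn-1-yl]silane | C[Si](C)(C)C#CCC/C=C(\C)CC/C=C(\C)CCC=C(C)C | intermediate (not isolated)
4 | (5E,9E)-6,10,14-trimethylpentadeca-5,9,13-trien-1-yne | C#CCC/C=C(\C)CC/C=C(\C)CCC=C(C)C | intermediate
5 | ethyl (S)-3,4-epoxybutanoate (ethyl 2-[(2S)-oxiran-2-yl]acetate) | CCOC(=O)C[C@H]1CO1 | starting material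
6 | ethyl (3R,9E,13E)-3-hydroxy-10,14,18-trimethylnonadeca-9,13,17-trien-5-ynoate | CCOC(=O)C[C@H](O)CC#CCC/C=C(\C)CC/C=C(\C)CCC=C(C)C | intermediate
7 | ethyl (3R,9E,13E)-2-[(dimethylamino)methyl]-3-hydroxy-10,14,18-trimethylnonadeca-9,13,17-trien-5-ynoate (C-2 epimers, center destroyed later) | CCOC(=O)C(CN(C)C)[C@H](O)CC#CCC/C=C(\C)CC/C=C(\C)CCC=C(C)C | intermediate (not isolated)
8 | N-methyl quaternary ammonium iodide of 7 (CH2NMe3+ I− in place of CH2NMe2) | CCOC(=O)C(C[N+](C)(C)C)[C@H](O)CC#CCC/C=C(\C)CC/C=C(\C)CCC=C(C)C.[I-] | intermediate (not isolated)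
9 | ethyl (3R,9E,13E)-3-hydroxy-10,14,18-trimethyl-2-methylidenenonadeca-9,13,17-trien-5-ynoate | C=C(C(=O)OCC)[C@H](O)CC#CCC/C=C(\C)CC/C=C(\C)CCC=C(C)C | intermediate
10 | ethyl (3R,9E,13E)-3-[(dimethylsilyl)oxy]-10,14,18-trimethyl-2-methylidenenonadeca-9,13,17-trien-5-ynoate | C=C(C(=O)OCC)[C@H](O[SiH](C)C)CC#CCC/C=C(\C)CC/C=C(\C)CCC=C(C)C | intermediate (not isolated)
11 | ethyl 2-[(6R)-2,2-dimethyl-3-[(3E,7E)-4,8,12-trimethyltrideca-3,7,11-trien-1-yl]-5,6-dihydro-2H-1,2-oxasilin-6-yl]prop-2-enoate | C=C(C(=O)OCC)[C@H]1CC=C(CC/C=C(\C)CC/C=C(\C)CCC=C(C)C)[Si](C)(C)O1 | intermediate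
12 | oxocarbenium triflate: ethyl (3R,5Z,9E,13E)-6-[dimethyl(trimethylsilyloxy)silyl]-10,14,18-trimethyl-2-methylidene-3-(methylideneoxonio)nonadeca-5,9,13,17-tetraenoate triflate | C=C(C(=O)OCC)[C@H]([O+]=C)C/C=C(/CC/C=C(\C)CC/C=C(\C)CCC=C(C)C)[Si](C)(C)O[Si](C)(C)C.[O-]S(=O)(=O)C(F)(F)F | intermediate (not isolated)
13 | ethyl 2-[(2R)-5-[(3E,7E)-4,8,12-trimethyltrideca-3,7,11-trien-1-yl]-3,6-dihydro-2H-pyran-2-yl]prop-2-enoate | C=C(C(=O)OCC)[C@H]1CC=C(CC/C=C(\C)CC/C=C(\C)CCC=C(C)C)CO1 | intermediate
14 | 2-[(2R)-5-[(3E,7E)-4,8,12-trimethyltrideca-3,7,11-trien-1-yl]-3,6-dihydro-2H-pyran-2-yl]prop-2-enoic acid | C=C(C(=O)O)[C@H]1CC=C(CC/C=C(\C)CC/C=C(\C)CCC=C(C)C)CO1 | target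

Total step count: 6. Longest linear sequence: 6 steps (2 → 4 → 6 → 9 → 11 → 13 → 14).

Steps most likely to fail

Step 5 (key step). The silylated formaldehyde may attack the chain alkenes (ene or Prins reaction) faster than the hindered siloxane oxygen. The siloxy-substituted silicon may also be too poor an electrofuge, so that the cation is diverted into protodesilylation or oligomerization, and traces of triflic acid may start a cationic cyclization of the polyene. The fallback uses known chemistry, sets out from 11 and comes back at 14. iBu2AlH (CH2Cl2, −78 °C) should reduce the ester to the oxasilinyl allylic alcohol F1 without touching the Si–O bond. MeLi (Et2O, −78 → 0 °C) should then open the oxasiline at silicon to the acyclic (Z)-vinyltrimethylsilane diol F2. The established silyl-Prins cyclization of this (Z)-4-silylbut-3-en-1-ol with paraformaldehyde and Me3SiOTf (CH2Cl2, −78 °C; K2CO3/MeOH work-up) should give the pyranyl allylic alcohol F3. MnO2 (CH2Cl2) should give the enal F4, and NaClO2/NaH2PO4/2-methyl-2-butene oxidation should deliver 14.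

Step 4. The cationic ruthenium catalyst may be sequestered by the acrylate or diverted into cycloisomerization of the 1,5-enyne unit. Silylation of the hindered allylic alcohol may also be incomplete, which would leave an intermolecular hydrosilylation with poor regiocontrol. The fallback sets out from 6 and comes back at 11; it inverts the order of events so that the ruthenium step runs before the acrylate exists. 6 is silylated with (HMe2Si)2NH to the dimethylsilyl ether F5 and cyclized with [Cp*Ru(MeCN)3]PF6 to the oxasilinyl acetate F6. Its ester enolate (LiN(iPr)2, 1.1 equiv, THF, −78 °C, trapped cold to avoid β-elimination) is aminomethylated with CH2=NMe2+ I− to the Mannich base F7. This is quaternized with MeI to the ammonium iodide F8 and eliminated with DBU to give 11.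

Step 2. Acylation of the alkynylborate by the ethyl ester (ynone formation) or base-induced isomerization of the β,γ-epoxy ester to a γ-hydroxy enoate may compete with epoxide opening. The fallback sets out from 4 and comes back at 6; it carries the future carboxyl carbon at the alcohol oxidation level through the C–C bond formation. The lithium acetylide of 4 with BF3·OEt2 opens (S)-2-[2-(tert-butyldimethylsilyloxy)ethyl]oxirane to the silyl ether alcohol F9. Bu4NF gives the 1,3-diol F10. TEMPO (cat.)/PhI(OAc)2 in MeCN/H2O oxidizes the primary alcohol selectively through the hydroxy aldehyde F11 to the β-hydroxy acid F12, and EtI/K2CO3 in DMF gives 6.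

Further compounds
F1 | step 5 | 2-[(6R)-2,2-dimethyl-3-[(3E,7E)-4,8,12-trimethyltrideca-3,7,11-trien-1-yl]-5,6-dihydro-2H-1,2-oxasilin-6-yl]prop-2-en-1-ol | C=C(CO)[C@H]1CC=C(CC/C=C(\C)CC/C=C(\C)CCC=C(C)C)[Si](C)(C)O1
F2 | step 5 | (3R,5Z,9E,13E)-10,14,18-trimethyl-2-methylidene-6-(trimethylsilyl)nonadeca-5,9,13,17-tetraene-1,3-diol | C=C(CO)[C@H](O)C/C=C(/CC/C=C(\C)CC/C=C(\C)CCC=C(C)C)[Si](C)(C)C
F3 | step 5 | 2-[(2R)-5-[(3E,7E)-4,8,12-trimethyltrideca-3,7,11-trien-1-yl]-3,6-dihydro-2H-pyran-2-yl]prop-2-en-1-ol | C=C(CO)[C@H]1CC=C(CC/C=C(\C)CC/C=C(\C)CCC=C(C)C)CO1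
F4 | step 5 | 2-[(2R)-5-[(3E,7E)-4,8,12-trimethyltrideca-3,7,11-trien-1-yl]-3,6-dihydro-2H-pyran-2-yl]prop-2-enal | C=C(C=O)[C@H]1CC=C(CC/C=C(\C)CC/C=C(\C)CCC=C(C)C)CO1
F5 | step 4 | ethyl (3R,9E,13E)-3-[(dimethylsilyl)oxy]-10,14,18-trimethylnonadeca-9,13,17-trien-5-ynoate | CCOC(=O)C[C@H](O[SiH](C)C)CC#CCC/C=C(\C)CC/C=C(\C)CCC=C(C)C
F6 | step 4 | ethyl 2-[(6R)-2,2-dimethyl-3-[(3E,7E)-4,8,12-trimethyltrideca-3,7,11-trien-1-yl]-5,6-dihydro-2H-1,2-oxasilin-6-yl]acetate | CCOC(=O)C[C@H]1CC=C(CC/C=C(\C)CC/C=C(\C)CCC=C(C)C)[Si](C)(C)O1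
F7 | step 4 | ethyl 3-(dimethylamino)-2-[(6R)-2,2-dimethyl-3-[(3E,7E)-4,8,12-trimethyltrideca-3,7,11-trien-1-yl]-5,6-dihydro-2H-1,2-oxasilin-6-yl]propanoate (C-2 epimers) | CCOC(=O)C(CN(C)C)[C@H]1CC=C(CC/C=C(\C)CC/C=C(\C)CCC=C(C)C)[Si](C)(C)O1
F8 | step 4 | N-methyl quaternary ammonium iodide of F7 | CCOC(=O)C(C[N+](C)(C)C)[C@H]1CC=C(CC/C=C(\C)CC/C=C(\C)CCC=C(C)C)[Si](C)(C)O1.[I-]
F9 | step 2 | (3R,9E,13E)-1-[(tert-butyldimethylsilyl)oxy]-10,14,18-trimethylnonadeca-9,13,17-trien-5-yn-3-ol | CC(C)(C)[Si](C)(C)OCC[C@H](O)CC#CCC/C=C(\C)CC/C=C(\C)CCC=C(C)C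
F10 | step 2 | (3R,9E,13E)-10,14,18-trimethylnonadeca-9,13,17-trien-5-yne-1,3-diol | OCC[C@H](O)CC#CCC/C=C(\C)CC/C=C(\C)CCC=C(C)C
F11 | step 2 | (3R,9E,13E)-3-hydroxy-10,14,18-trimethylnonadeca-9,13,17-trien-5-ynal | O=CC[C@H](O)CC#CCC/C=C(\C)CC/C=C(\C)CCC=C(C)C
F12 | step 2 | (3R,9E,13E)-3-hydroxy-10,14,18-trimethylnonadeca-9,13,17-trien-5-ynoic acid | OC(=O)C[C@H](O)CC#CCC/C=C(\C)CC/C=C(\C)CCC=C(C)C
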